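**Retrosynthetic overview**

- Presumed biosynthesis: a 3-alkylitaconate (fatty acyl unit plus oxaloacetate, then dehydration and decarboxylation) is oxygenated at the chain carbon next to C-3. That oxygen closes the γ-lactone on the acrylic, methylene-bearing carboxyl, and the other carboxyl stays free.
- The same ring closure is used here: the lactone C–O bond is opened to a γ-hydroxy-alkylitaconate held as its cyclic anhydride, and the C-2/C-3 bond is then cut to 14-acetoxytetradecanal plus itaconic anhydride.
- One aldol–lactonisation cascade therefore delivers the exo-methylene, the free acid, both stereocentres and the ring, with no protecting group on the acid.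
- The aldehyde comes from tetradecane-1,14-diol by mono-acetylation and oxidation. The γ-lactone is the only ring and is formed last.

In step 3, whichever pseudo-enantiomer of the squaramide directs Si-face attack on the aldehyde is used.

**Route**

Step 1
Reactants: 1 tetradecane-1,14-diol
Product: 2 tetradecane-1,14-diol monoacetate (14-hydroxytetradecyl acetate)
Conditions: Ac2O (0.9 equiv), pyridine, CH2Cl2/THF, 0 °C to rt; recovered diol recycled
Reagents that add atoms: acetic anhydride, CC(=O)OC(C)=O
Why: O-acetylation (nucleophilic acyl substitution) of a symmetrical diol with a deficit of anhydride gives the monoacetate statistically, separable from diol and diacetate by chromatography; no stereocentre is involved.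

Step 2
Reactants: 2 tetradecane-1,14-diol monoacetate
Product: 3 ω-acetoxy aldehyde (14-oxotetradecyl acetate)
Conditions: TEMPO (10 mol %), PhI(OAc)2 (1.1 equiv), CH2Cl2, rt
Reagents that add atoms: none
Why: TEMPO/PhI(OAc)2 oxoammonium oxidation takes a primary alcohol to the aldehyde without over-oxidation in anhydrous CH2Cl2 and leaves the acetate untouched; no stereocentre is involved.

Step 3
Reactants: 3 ω-acetoxy aldehyde (14-oxotetradecyl acetate); 4 itaconic anhydride (3-methylideneoxolane-2,5-dione)
Product: 6 (2R,3S)-2-(13-acetoxytridecyl)-4-methylidene-5-oxooxolane-3-carboxylic acid, via hydroxy anhydride aldol adduct 5 (not isolated)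
Conditions: 4 (2 equiv, syringe pump, 6 h), quinidine- or quinine-derived 3,5-bis(trifluoromethyl)phenyl squaramide (9-amino-9-deoxy-epi series, 10 mol %, pseudo-enantiomer that gives the drawn configuration), MTBE, −15 °C to rt; then 1 M HCl wash
Reagents that add atoms: none
Why: Proposed new method: the ring CH2 of 4 (α to an anhydride carbonyl and allylic to the acrylate) is acidic enough for the quinuclidine nitrogen to form an ion-paired dienolate, which adds through its α-carbon to the Si face of the squaramide-bound aldehyde in an open transition state, setting C-2 (R) and C-3 (S) in the trans relationship; the alkoxide of 5 can reach only the conjugated carbonyl in a five-membered (5-exo-trig) closure, which opens the anhydride, frees the C-3 carboxyl and makes the cascade irreversible, the same O-acylation on the acrylic carboxyl that closes the ring in nature; the closest known reaction types are the Perkin–Fittig paraconic acid synthesis (succinic anhydride plus aldehyde under amine/Lewis acid) and the squaramide-catalysed enantioselective formal cycloaddition of enolisable homophthalic and aryl-succinic anhydrides to aldehydes.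

**Compound list**

1 | tetradecane-1,14-diol | OCCCCCCCCCCCCCCO | starting material
2 | tetradecane-1,14-diol monoacetate (14-hydroxytetradecyl acetate) | CC(=O)OCCCCCCCCCCCCCCO | intermediate
3 | 14-oxotetradecyl acetate (14-acetoxytetradecanal) | CC(=O)OCCCCCCCCCCCCCC=O | intermediate
4 | itaconic anhydride (3-methylideneoxolane-2,5-dione) | C=C1CC(=O)OC1=O | starting material
5 | (3S)-3-[(1R)-14-acetoxy-1-hydroxytetradecyl]-4-methylideneoxolane-2,5-dione (aldol adduct, not isolated) | C=C1C(=O)OC(=O)[C@@H]1[C@H](O)CCCCCCCCCCCCCOC(C)=O | intermediate
6 | (2R,3S)-2-(13-acetoxytridecyl)-4-methylidene-5-oxooxolane-3-carboxylic acid | C=C1C(=O)O[C@H](CCCCCCCCCCCCCOC(C)=O)[C@H]1C(=O)O | target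

**Step count and risks**

Total step count: 3. Longest linear sequence: 3 steps (1 → 2 → 3 → 6).

Steps most likely to fail, in order of risk:

1. Step 3. Risks: the amine can isomerise 4 to citraconic anhydride faster than the aldol; the dienolate may react at its γ-carbon (the exo-CH2); the anhydride may oligomerise by Michael addition; ee or trans:cis may be modest with an unbranched aliphatic aldehyde.
 Fallback (sets out from 3, comes back at 6): the itaconate nucleophile is replaced by an allyl-chromium reagent. Itaconic acid is esterified with isobutene (cat. H2SO4) to di-tert-butyl itaconate F1, which adds bromine to give di-tert-butyl 2-bromo-2-(bromomethyl)butanedioate F2 and then loses HBr with Et3N to give di-tert-butyl 2-(bromomethyl)fumarate F3. A chromium-catalysed asymmetric Nozaki–Hiyama–Kishi 2-(alkoxycarbonyl)allylation of 3 with F3 (CrCl2 10 mol %, chiral carbazole-bis(oxazoline) ligand, Mn, TMSCl, THF, dilute acid work-up) gives di-tert-butyl (2S)-2-[(1R)-14-acetoxy-1-hydroxytetradecyl]-3-methylidenebutanedioate F4. TFA in CH2Cl2 then removes both tert-butyl groups, and the freed γ-hydroxy-itaconic acid lactonises on its acrylic carboxyl to 6 with the acetate intact.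

2. Step 2. Risks: over-oxidation to the acid, and loss of the long-chain aldehyde by air oxidation or trimerisation on handling.
 Fallback (sets out from 2, comes back at 3): the alcohol is not oxidised directly. Compound 2 is converted (I2, PPh3, imidazole) into 14-iodotetradecyl acetate F5, and a Kornblum oxidation (DMSO, NaHCO3, 110 °C) turns the iodide into 3, with no reagent present that can carry the aldehyde on to the acid.

3. Step 1. Risk: statistical acetylation gives at best about half monoacetate per pass and needs separation from diol and diacetate.
 Fallback (sets out from 1, comes back at 2): the two ends are differentiated by substitution instead of acylation. Phase-controlled monobromination of 1 (48 % aq. HBr, toluene, reflux) gives 14-bromotetradecan-1-ol F6 selectively, and acetate displacement (KOAc, DMF, 80 °C) gives 2.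

**Further compounds**

F1 | step 3 | di-tert-butyl itaconate (di-tert-butyl 2-methylidenebutanedioate) | C=C(CC(=O)OC(C)(C)C)C(=O)OC(C)(C)C
F2 | step 3 | di-tert-butyl 2-bromo-2-(bromomethyl)butanedioate (racemic) | BrCC(Br)(CC(=O)OC(C)(C)C)C(=O)OC(C)(C)C
F3 | step 3 | di-tert-butyl 2-(bromomethyl)fumarate (ester groups trans, 2Z by CIP) | BrC/C(=C\C(=O)OC(C)(C)C)C(=O)OC(C)(C)C
F4 | step 3 | di-tert-butyl (2S)-2-[(1R)-14-acetoxy-1-hydroxytetradecyl]-3-methylidenebutanedioate | C=C(C(=O)OC(C)(C)C)[C@H](C(=O)OC(C)(C)C)[C@H](O)CCCCCCCCCCCCCOC(C)=O
F5 | step 2 | 14-iodotetradecyl acetate | CC(=O)OCCCCCCCCCCCCCCI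
F6 | step 1 | 14-bromotetradecan-1-ol | OCCCCCCCCCCCCCCBr
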